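**Retrosynthetic overview**

1. The target is a 2,4,6-trisubstituted oxane, (2R,4R,6S): the C4 and C6 substituents are cis and the C2 aryl group is trans to both (axial), so it is the less stable C2 epimer and no acid may be used once C2 is set. The end game is acylation of ring A (aryl-Mg plus a cinnamoyl Weinreb amide) and fluoride desilylation.
2. The C2–aryl bond comes from axial arylation of the oxocarbenium ion released from an oxan-2-yl sulfone, so C2 is carried as a lactone carbonyl. C4 is set by hydrogenation of a C3=C4 enoate anti to the C6 chain.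
3. Key disconnection: the (6S)-4-aryl-5,6-dihydro-2H-pyran-2-one is split into a 3-arylbut-3-enoate and a 3-arylpropanal. One operation forms C5–C6 (vinylogous aldol) and O1–C2 (lactonization).
4. Enabling feature: in the oxane ring, O1 lies between the carbinol carbon C6 and C2, which is both benzylic and O-bound. With C2 at the carboxyl level and C3=C4 unsaturated, O1–C2(=O)–C3=C4(aryl)–C5H2–C6H(O) is the retron of a vinylogous aldol lactone, C5 being the γ-carbon of a dienolate.
5. Ring order: the oxane, made as the δ-lactone in step 6, is the only ring formed; the four benzene rings are bought.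

Key step: step 6

Abbreviations: TBS = tert-butyldimethylsilyl; Bn = benzyl. Oxane numbering throughout: O1, C2 (bears the 4-oxygenated phenyl group), C4 (bears ring A, the methoxylated ring), C6 (bears the 2-arylethyl chain).

Assumption: the (R)-ligand in step 6 is taken to give the (6S)-lactone; if a test run shows the opposite sense, the (S)-ligand is used and nothing else changes.

**Route**

Step 1
Reactants: 1 methyl 3-(4-hydroxyphenyl)propanoate
Product: 2 methyl 3-[4-(tert-butyldimethylsilyloxy)phenyl]propanoate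
Conditions: TBSCl, imidazole, DMF, rt
Reagents that add atoms: tert-butyldimethylsilyl chloride, CC(C)(C)[Si](C)(C)Cl
Why: Imidazole-assisted O-silylation masks the acidic phenol as an aryl silyl ether that should survive bases, hydrides, hydrogenation and organometallics and leave with fluoride at the end.

Step 2
Reactants: 2 methyl 3-[4-(tert-butyldimethylsilyloxy)phenyl]propanoate
Product: 3 3-[4-(tert-butyldimethylsilyloxy)phenyl]propanal
Conditions: i-Bu2AlH (1.05 equiv), CH2Cl2, −78 °C; aqueous potassium sodium tartrate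
Reagents that add atoms: none
Why: Partial ester reduction with i-Bu2AlH stops at the aldehyde because the tetrahedral aluminium hemiacetal is stable at −78 °C.

Step 3
Reactants: 4 1-(2,6-dihydroxy-4-methoxyphenyl)ethan-1-one
Product: 5 1-[2,6-bis(benzyloxy)-4-methoxyphenyl]ethan-1-one
Conditions: BnBr (2.5 equiv), K2CO3, DMF, 60 °C
Reagents that add atoms: benzyl bromide, BrCc1ccccc1
Why: Williamson etherification of both chelated phenols gives benzyl ethers, which cannot migrate to a neighbouring enolate and are removed for free in step 7.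

Step 4
Reactants: 5 1-[2,6-bis(benzyloxy)-4-methoxyphenyl]ethan-1-one
Product: 6 1-[2,6-bis(benzyloxy)-4-methoxyphenyl]ethenyl trifluoromethanesulfonate
Conditions: KN(SiMe3)2, THF, −78 °C; then PhNTf2, −78 → 0 °C; aq NH4Cl
Reagents that add atoms: N-phenylbis(trifluoromethanesulfonimide), O=S(=O)(N(c1ccccc1)S(=O)(=O)C(F)(F)F)C(F)(F)F
Why: The acetyl methyl group is the only enolizable position and O-sulfonylation of its potassium enolate gives the 1-arylvinyl triflate (enol triflate formation), so the hindered carbonyl is used through its enolate instead of being attacked.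

Step 5
Reactants: 6 1-[2,6-bis(benzyloxy)-4-methoxyphenyl]ethenyl trifluoromethanesulfonate; 7 ethyl bromoacetate
Product: 9 ethyl 3-[2,6-bis(benzyloxy)-4-methoxyphenyl]but-3-enoate, via zinc ester enolate BrZnCH2CO2Et 8 (not isolated)
Conditions: 7, Zn dust (Me3SiCl-activated), THF, rt; then 6, Pd(PPh3)4 (5 mol%), THF, 50 °C
Reagents that add atoms: none
Why: Negishi-type coupling of the Reformatsky reagent with the vinyl triflate (oxidative addition, transmetalation from zinc, reductive elimination) should give the β,γ-unsaturated ester with the double bond fixed in the 1,1-disubstituted position.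

Step 6
Reactants: 9 ethyl 3-[2,6-bis(benzyloxy)-4-methoxyphenyl]but-3-enoate; 3 3-[4-(tert-butyldimethylsilyloxy)phenyl]propanal
Product: 11 (6S)-4-[2,6-bis(benzyloxy)-4-methoxyphenyl]-6-{2-[4-(tert-butyldimethylsilyloxy)phenyl]ethyl}-5,6-dihydro-2H-pyran-2-one, via open-chain (2E,5S)-5-hydroxy enoate 10 (not isolated)
Conditions: [Cu(MeCN)4]PF6 (5 mol%), (R)-DTBM-SEGPHOS (6 mol%), Barton's base (10 mol%), THF, −20 °C → rt, slow addition of 3
Reagents that add atoms: none
Why: The amine base deprotonates the α-CH2 of 9 within the coordination sphere of the cationic copper–bisphosphine complex, and the chiral copper dienolate attacks aldehyde 3 through its terminal γ-CH2 in a six-membered allylcopper transition state (C5–C6 bond); the copper alkoxide 10 then adds to its own ester carbonyl and expels ethoxide (O1–C2 bond), which regenerates the basic catalyst. The closest known reaction type is the copper–bisphosphine-catalysed direct asymmetric vinylogous aldol–lactonization of β,γ-unsaturated esters with aldehydes to α,β-unsaturated δ-lactones. The one ring that closes, the 5,6-dihydropyran-2-one, forms by 6-exo-trig acyl substitution. The new stereocenter C6 is set under catalyst control by the chiral ligand, which selects the aldehyde face (S wanted); no other stereocenter is present. The step needs γ- over α-attack, which the cyclic allylcopper transition state and the crowded aryl-bearing carbon next to Cα should secure, and a new C3=C4 bond with the ester cis to C5, which should follow because the ester sits pseudo-axial beside the bulky C4 aryl group in that transition state and any trans isomer can re-enter through the dienolate. Slow addition of 3 keeps aldehyde self-condensation down.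

Step 7
Reactants: 11 (6S)-4-[2,6-bis(benzyloxy)-4-methoxyphenyl]-6-{2-[4-(tert-butyldimethylsilyloxy)phenyl]ethyl}-5,6-dihydro-2H-pyran-2-one
Product: 12 (4R,6S)-6-{2-[4-(tert-butyldimethylsilyloxy)phenyl]ethyl}-4-(2,6-dihydroxy-4-methoxyphenyl)oxan-2-one
Conditions: H2 (3 atm), 10% Pd/C, EtOAc, rt
Reagents that add atoms: none
Why: Catalytic hydrogenation should deliver H2 to C3=C4 from the face opposite the pseudo-equatorial C6 chain of the half-chair lactone, placing the aryl group cis to it (4R, substrate control), while the same catalyst hydrogenolyses both benzyl ethers; the lactone C6–O bond is not benzylic and the silyl ether is inert.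

Step 8
Reactants: 12 (4R,6S)-6-{2-[4-(tert-butyldimethylsilyloxy)phenyl]ethyl}-4-(2,6-dihydroxy-4-methoxyphenyl)oxan-2-one
Product: 13 (4R,6S)-4-[2,6-bis(tert-butyldimethylsilyloxy)-4-methoxyphenyl]-6-{2-[4-(tert-butyldimethylsilyloxy)phenyl]ethyl}oxan-2-one
Conditions: TBSCl (2.5 equiv), imidazole, DMF, rt → 40 °C
Reagents that add atoms: tert-butyldimethylsilyl chloride, CC(C)(C)[Si](C)(C)Cl
Why: Imidazole-assisted silylation protects the two ring A phenols only now, because next to an enolate they would have migrated, and from here they allow a fluoride end game.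

Step 9
Reactants: 13 (4R,6S)-4-[2,6-bis(tert-butyldimethylsilyloxy)-4-methoxyphenyl]-6-{2-[4-(tert-butyldimethylsilyloxy)phenyl]ethyl}oxan-2-one
Product: 14 (4R,6S)-4-[2,6-bis(tert-butyldimethylsilyloxy)-4-methoxyphenyl]-6-{2-[4-(tert-butyldimethylsilyloxy)phenyl]ethyl}oxan-2-ol (both C2 epimers)
Conditions: i-Bu2AlH (1.1 equiv), CH2Cl2, −78 °C; aqueous potassium sodium tartrate
Reagents that add atoms: none
Why: Half-reduction of the δ-lactone to the lactol with i-Bu2AlH at −78 °C brings C2 to the aldehyde level without touching C4 or C6.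

Step 10
Reactants: 14 (4R,6S)-4-[2,6-bis(tert-butyldimethylsilyloxy)-4-methoxyphenyl]-6-{2-[4-(tert-butyldimethylsilyloxy)phenyl]ethyl}oxan-2-ol
Product: 15 (4R,6S)-4-[2,6-bis(tert-butyldimethylsilyloxy)-4-methoxyphenyl]-6-{2-[4-(tert-butyldimethylsilyloxy)phenyl]ethyl}-2-(phenylsulfonyl)oxane (both C2 epimers)
Conditions: PhSO2H, CaCl2, CH2Cl2, rt
Reagents that add atoms: benzenesulfinic acid, OS(=O)c1ccccc1
Why: Acid-promoted exchange at the anomeric carbon through the oxocarbenium ion (anomeric sulfone formation) gives a stable precursor of that ion; the aryl silyl ethers should tolerate the weak acid.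

Step 11
Reactants: 15 (4R,6S)-4-[2,6-bis(tert-butyldimethylsilyloxy)-4-methoxyphenyl]-6-{2-[4-(tert-butyldimethylsilyloxy)phenyl]ethyl}-2-(phenylsulfonyl)oxane; 16 (4-bromophenoxy)(tert-butyl)dimethylsilane
Product: 19 (2R,4R,6S)-4-[2,6-bis(tert-butyldimethylsilyloxy)-4-methoxyphenyl]-2-[4-(tert-butyldimethylsilyloxy)phenyl]-6-{2-[4-(tert-butyldimethylsilyloxy)phenyl]ethyl}oxane, via arylmagnesium bromide 17 (not isolated), via diarylzinc 18 (not isolated)
Conditions: 16 (3 equiv), Mg, THF; ZnBr2 (1.5 equiv), rt; then 15, THF, rt; aq NH4Cl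
Reagents that add atoms: none
Why: The magnesium and zinc halides ionize the sulfone to the oxocarbenium ion, whose half-chair keeps the C4 aryl group and C6 chain pseudo-equatorial, and the arylzinc should attack along the axial trajectory through a chair-like transition state, placing the new aryl group trans to both (2R, stereoelectronic control; substitution of 2-sulfonyl cyclic ethers by organozinc reagents).

Step 12
Reactants: 19 (2R,4R,6S)-4-[2,6-bis(tert-butyldimethylsilyloxy)-4-methoxyphenyl]-2-[4-(tert-butyldimethylsilyloxy)phenyl]-6-{2-[4-(tert-butyldimethylsilyloxy)phenyl]ethyl}oxane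
Product: 20 (2R,4R,6S)-4-[2,6-bis(tert-butyldimethylsilyloxy)-3-iodo-4-methoxyphenyl]-2-[4-(tert-butyldimethylsilyloxy)phenyl]-6-{2-[4-(tert-butyldimethylsilyloxy)phenyl]ethyl}oxane
Conditions: NIS (1.05 equiv), MeCN, 0 °C, dark
Reagents that add atoms: N-iodosuccinimide, O=C1CCC(=O)N1I
Why: Electrophilic aromatic iodination should go to ring A, the only ring with three oxygen donors, at either of its two equivalent free positions, under neutral conditions that do not ionize the C2–O1 bond.

Step 13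
Reactants: 21 4-(tert-butyldimethylsilyloxy)benzaldehyde; 22 diethyl {2-[methoxy(methyl)amino]-2-oxoethyl}phosphonate
Product: 23 (2E)-3-[4-(tert-butyldimethylsilyloxy)phenyl]-N-methoxy-N-methylprop-2-enamide
Conditions: NaH, THF, 0 °C → rt
Reagents that add atoms: none
Why: Horner–Wadsworth–Emmons olefination with a stabilized phosphonate anion gives the (E)-enamide.

Step 14
Reactants: 20 (2R,4R,6S)-4-[2,6-bis(tert-butyldimethylsilyloxy)-3-iodo-4-methoxyphenyl]-2-[4-(tert-butyldimethylsilyloxy)phenyl]-6-{2-[4-(tert-butyldimethylsilyloxy)phenyl]ethyl}oxane; 23 (2E)-3-[4-(tert-butyldimethylsilyloxy)phenyl]-N-methoxy-N-methylprop-2-enamide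
Product: 25 (2E)-1-{2,4-bis(tert-butyldimethylsilyloxy)-3-[(2R,4R,6S)-2-[4-(tert-butyldimethylsilyloxy)phenyl]-6-{2-[4-(tert-butyldimethylsilyloxy)phenyl]ethyl}oxan-4-yl]-6-methoxyphenyl}-3-[4-(tert-butyldimethylsilyloxy)phenyl]prop-2-en-1-one, via arylmagnesium chloride 24 (not isolated)
Conditions: i-PrMgCl·LiCl (1.1 equiv), THF, −20 → 0 °C; then 23 (1.5 equiv), 0 °C → rt; aq NH4Cl
Reagents that add atoms: none
Why: Iodine–magnesium exchange gives an aryl Grignard reagent that should not suffer silyl migration, and its addition to the Weinreb amide gives a chelated tetrahedral intermediate that releases the enone only on work-up, so over-addition and conjugate addition to the chalcone are excluded (Weinreb ketone synthesis).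

Step 15
Reactants: 25 (2E)-1-{2,4-bis(tert-butyldimethylsilyloxy)-3-[(2R,4R,6S)-2-[4-(tert-butyldimethylsilyloxy)phenyl]-6-{2-[4-(tert-butyldimethylsilyloxy)phenyl]ethyl}oxan-4-yl]-6-methoxyphenyl}-3-[4-(tert-butyldimethylsilyloxy)phenyl]prop-2-en-1-one
Product: 26 (2E)-1-{2,4-dihydroxy-3-[(2R,4R,6S)-2-(4-hydroxyphenyl)-6-[2-(4-hydroxyphenyl)ethyl]oxan-4-yl]-6-methoxyphenyl}-3-(4-hydroxyphenyl)prop-2-en-1-one (CNP0215517.2)
Conditions: Bu4NF (5 equiv), AcOH (5 equiv), THF, 0 °C → rt
Reagents that add atoms: none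
Why: Fluoride cleaves the four aryl silyl ethers, and buffering with AcOH keeps the medium near neutral so that neither the axial benzylic C2–O1 bond (quinone-methide opening) nor the 2'-hydroxychalcone (flavanone closure) should equilibrate.

**Compound list**

1 | methyl 3-(4-hydroxyphenyl)propanoate | COC(=O)CCc1ccc(O)cc1 | starting material
2 | methyl 3-[4-(tert-butyldimethylsilyloxy)phenyl]propanoate | COC(=O)CCc1ccc(O[Si](C)(C)C(C)(C)C)cc1 | intermediate
3 | 3-[4-(tert-butyldimethylsilyloxy)phenyl]propanal | O=CCCc1ccc(O[Si](C)(C)C(C)(C)C)cc1 | intermediate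
4 | 1-(2,6-dihydroxy-4-methoxyphenyl)ethan-1-one | CC(=O)c1c(O)cc(OC)cc1O | starting material
5 | 1-[2,6-bis(benzyloxy)-4-methoxyphenyl]ethan-1-one | CC(=O)c1c(OCc2ccccc2)cc(OC)cc1OCc1ccccc1 | intermediate
6 | 1-[2,6-bis(benzyloxy)-4-methoxyphenyl]ethenyl trifluoromethanesulfonate | C=C(OS(=O)(=O)C(F)(F)F)c1c(OCc2ccccc2)cc(OC)cc1OCc1ccccc1 | intermediate
7 | ethyl bromoacetate | CCOC(=O)CBr | starting material
8 | bromo(2-ethoxy-2-oxoethyl)zinc | CCOC(=O)C[Zn]Br | intermediate
9 | ethyl 3-[2,6-bis(benzyloxy)-4-methoxyphenyl]but-3-enoate | CCOC(=O)CC(=C)c1c(OCc2ccccc2)cc(OC)cc1OCc1ccccc1 | intermediate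
10 | ethyl (2E,5S)-3-[2,6-bis(benzyloxy)-4-methoxyphenyl]-7-[4-(tert-butyldimethylsilyloxy)phenyl]-5-hydroxyhept-2-enoate (formed as its copper alkoxide) | CCOC(=O)/C=C(\C[C@@H](O)CCc1ccc(O[Si](C)(C)C(C)(C)C)cc1)c1c(OCc2ccccc2)cc(OC)cc1OCc1ccccc1 | intermediate
11 | (6S)-4-[2,6-bis(benzyloxy)-4-methoxyphenyl]-6-{2-[4-(tert-butyldimethylsilyloxy)phenyl]ethyl}-5,6-dihydro-2H-pyran-2-one | COc1cc(OCc2ccccc2)c(C2=CC(=O)O[C@@H](CCc3ccc(O[Si](C)(C)C(C)(C)C)cc3)C2)c(OCc2ccccc2)c1 | intermediate
12 | (4R,6S)-6-{2-[4-(tert-butyldimethylsilyloxy)phenyl]ethyl}-4-(2,6-dihydroxy-4-methoxyphenyl)oxan-2-one | COc1cc(O)c([C@@H]2C[C@H](CCc3ccc(O[Si](C)(C)C(C)(C)C)cc3)OC(=O)C2)c(O)c1 | intermediate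
13 | (4R,6S)-4-[2,6-bis(tert-butyldimethylsilyloxy)-4-methoxyphenyl]-6-{2-[4-(tert-butyldimethylsilyloxy)phenyl]ethyl}oxan-2-one | COc1cc(O[Si](C)(C)C(C)(C)C)c([C@@H]2C[C@H](CCc3ccc(O[Si](C)(C)C(C)(C)C)cc3)OC(=O)C2)c(O[Si](C)(C)C(C)(C)C)c1 | intermediate
14 | (4R,6S)-4-[2,6-bis(tert-butyldimethylsilyloxy)-4-methoxyphenyl]-6-{2-[4-(tert-butyldimethylsilyloxy)phenyl]ethyl}oxan-2-ol (both C2 epimers) | COc1cc(O[Si](C)(C)C(C)(C)C)c([C@@H]2C[C@H](CCc3ccc(O[Si](C)(C)C(C)(C)C)cc3)OC(O)C2)c(O[Si](C)(C)C(C)(C)C)c1 | intermediate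
15 | (4R,6S)-4-[2,6-bis(tert-butyldimethylsilyloxy)-4-methoxyphenyl]-6-{2-[4-(tert-butyldimethylsilyloxy)phenyl]ethyl}-2-(phenylsulfonyl)oxane (both C2 epimers) | COc1cc(O[Si](C)(C)C(C)(C)C)c([C@@H]2C[C@H](CCc3ccc(O[Si](C)(C)C(C)(C)C)cc3)OC(S(=O)(=O)c3ccccc3)C2)c(O[Si](C)(C)C(C)(C)C)c1 | intermediate
16 | (4-bromophenoxy)(tert-butyl)dimethylsilane | CC(C)(C)[Si](C)(C)Oc1ccc(Br)cc1 | starting material
17 | [4-(tert-butyldimethylsilyloxy)phenyl]magnesium bromide | CC(C)(C)[Si](C)(C)Oc1ccc([Mg]Br)cc1 | intermediate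
18 | bis[4-(tert-butyldimethylsilyloxy)phenyl]zinc | CC(C)(C)[Si](C)(C)Oc1ccc([Zn]c2ccc(O[Si](C)(C)C(C)(C)C)cc2)cc1 | intermediate
19 | (2R,4R,6S)-4-[2,6-bis(tert-butyldimethylsilyloxy)-4-methoxyphenyl]-2-[4-(tert-butyldimethylsilyloxy)phenyl]-6-{2-[4-(tert-butyldimethylsilyloxy)phenyl]ethyl}oxane | COc1cc(O[Si](C)(C)C(C)(C)C)c([C@@H]2C[C@H](CCc3ccc(O[Si](C)(C)C(C)(C)C)cc3)O[C@@H](c3ccc(O[Si](C)(C)C(C)(C)C)cc3)C2)c(O[Si](C)(C)C(C)(C)C)c1 | intermediate
20 | (2R,4R,6S)-4-[2,6-bis(tert-butyldimethylsilyloxy)-3-iodo-4-methoxyphenyl]-2-[4-(tert-butyldimethylsilyloxy)phenyl]-6-{2-[4-(tert-butyldimethylsilyloxy)phenyl]ethyl}oxane | COc1cc(O[Si](C)(C)C(C)(C)C)c([C@@H]2C[C@H](CCc3ccc(O[Si](C)(C)C(C)(C)C)cc3)O[C@@H](c3ccc(O[Si](C)(C)C(C)(C)C)cc3)C2)c(O[Si](C)(C)C(C)(C)C)c1I | intermediate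
21 | 4-(tert-butyldimethylsilyloxy)benzaldehyde | O=Cc1ccc(O[Si](C)(C)C(C)(C)C)cc1 | starting material
22 | diethyl {2-[methoxy(methyl)amino]-2-oxoethyl}phosphonate | CCOP(=O)(OCC)CC(=O)N(C)OC | starting material
23 | (2E)-3-[4-(tert-butyldimethylsilyloxy)phenyl]-N-methoxy-N-methylprop-2-enamide | CON(C)C(=O)/C=C/c1ccc(O[Si](C)(C)C(C)(C)C)cc1 | intermediate
24 | arylmagnesium chloride from 20 (Mg in place of I) | COc1cc(O[Si](C)(C)C(C)(C)C)c([C@@H]2C[C@H](CCc3ccc(O[Si](C)(C)C(C)(C)C)cc3)O[C@@H](c3ccc(O[Si](C)(C)C(C)(C)C)cc3)C2)c(O[Si](C)(C)C(C)(C)C)c1[Mg]Cl | intermediate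
25 | (2E)-1-{2,4-bis(tert-butyldimethylsilyloxy)-3-[(2R,4R,6S)-2-[4-(tert-butyldimethylsilyloxy)phenyl]-6-{2-[4-(tert-butyldimethylsilyloxy)phenyl]ethyl}oxan-4-yl]-6-methoxyphenyl}-3-[4-(tert-butyldimethylsilyloxy)phenyl]prop-2-en-1-one | COc1cc(O[Si](C)(C)C(C)(C)C)c([C@@H]2C[C@H](CCc3ccc(O[Si](C)(C)C(C)(C)C)cc3)O[C@@H](c3ccc(O[Si](C)(C)C(C)(C)C)cc3)C2)c(O[Si](C)(C)C(C)(C)C)c1C(=O)/C=C/c1ccc(O[Si](C)(C)C(C)(C)C)cc1 | intermediate
26 | (2E)-1-{2,4-dihydroxy-3-[(2R,4R,6S)-2-(4-hydroxyphenyl)-6-[2-(4-hydroxyphenyl)ethyl]oxan-4-yl]-6-methoxyphenyl}-3-(4-hydroxyphenyl)prop-2-en-1-one | COc1cc(O)c([C@@H]2C[C@H](CCc3ccc(O)cc3)O[C@@H](c3ccc(O)cc3)C2)c(O)c1C(=O)/C=C/c1ccc(O)cc1 | target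

**Step count and risks**

Total step count: 15. Longest linear sequence: 12 steps (from 4: steps 3 to 12, then 14 and 15).

Steps most likely to fail:

1. Step 6 (key step). The twisted, doubly ortho-substituted aryl group crowds the copper dienolate, so turnover may be slow, attack may occur at Cα instead of Cγ, the aldehyde may self-condense, or enantiofacial discrimination may be poor. Fallback: the route sets out from ketone 5 and aldehyde 3. A boron aldol reaction of the methyl ketone (the Ipc2BCl antipode that gives the 3S carbinol, Et3N, then 3, oxidative work-up) would give (3S)-1-[2,6-bis(benzyloxy)-4-methoxyphenyl]-5-[4-(tert-butyldimethylsilyloxy)phenyl]-3-hydroxypentan-1-one F1. Esterification with diethylphosphonoacetic acid (DCC, DMAP) would give the phosphonoacetate ester F2. An intramolecular Horner–Wadsworth–Emmons reaction (LiCl, DBU, MeCN) would then close the unsaturated lactone and rejoin the route at 11. Here C5–C6 comes from a ketone aldol, O1–C2 from an esterification and C3=C4 from the olefination.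

2. Step 11. The Lewis acids can re-ionize the benzylic, para-oxygenated C2–O1 bond of the product, which would let the kinetic axial aryl isomer drift to the all-equatorial 2,6-cis epimer; the oxocarbenium ion can also lose a proton to the enol ether, or the axial preference may be too small. Fallback: polarity reversal from sulfone 15. Reductive lithiation (lithium 4,4'-di-tert-butylbiphenylide, THF, −78 °C) would give the configurationally stable axial 2-lithio-oxane, trapped with Bu3SnCl as the axial stannane (2S,4R,6S)-tributyl{4-[2,6-bis(tert-butyldimethylsilyloxy)-4-methoxyphenyl]-6-{2-[4-(tert-butyldimethylsilyloxy)phenyl]ethyl}oxan-2-yl}stannane F3. A stereoretentive Stille-type coupling with aryl bromide 16 (Pd2(dba)3, JackiePhos, CuCl, KF, dioxane) would then give 19 without any cation at C2.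

3. Step 14. The aryl Grignard reagent is flanked by OMe and OSi groups, so addition to the amide may be slow, may turn to conjugate addition, or the reagent may simply be protonated. Fallback: aldehyde 21 would be homologated with Ph3P=CHCHO to (2E)-3-[4-(tert-butyldimethylsilyloxy)phenyl]prop-2-enal F4. The arylmagnesium chloride 24 made from 20 would add to this far more electrophilic aldehyde to give the allylic, benzylic alcohol F5 (both carbinol epimers), and oxidation with MnO2 would return to 25.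

**Further compounds**

F1 | step 6 | (3S)-1-[2,6-bis(benzyloxy)-4-methoxyphenyl]-5-[4-(tert-butyldimethylsilyloxy)phenyl]-3-hydroxypentan-1-one | O=C(C[C@@H](O)CCc1ccc(O[Si](C)(C)C(C)(C)C)cc1)c1c(OCc2ccccc2)cc(OC)cc1OCc1ccccc1
F2 | step 6 | (3S)-1-[2,6-bis(benzyloxy)-4-methoxyphenyl]-5-[4-(tert-butyldimethylsilyloxy)phenyl]-1-oxopentan-3-yl (diethoxyphosphoryl)acetate | CCOP(=O)(OCC)CC(=O)O[C@H](CC(=O)c1c(OCc2ccccc2)cc(OC)cc1OCc1ccccc1)CCc1ccc(O[Si](C)(C)C(C)(C)C)cc1
F3 | step 11 | (2S,4R,6S)-tributyl{4-[2,6-bis(tert-butyldimethylsilyloxy)-4-methoxyphenyl]-6-{2-[4-(tert-butyldimethylsilyloxy)phenyl]ethyl}oxan-2-yl}stannane (tin axial) | COc1cc(O[Si](C)(C)C(C)(C)C)c([C@@H]2C[C@H](CCc3ccc(O[Si](C)(C)C(C)(C)C)cc3)O[C@@H]([Sn](CCCC)(CCCC)CCCC)C2)c(O[Si](C)(C)C(C)(C)C)c1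
F4 | step 14 | (2E)-3-[4-(tert-butyldimethylsilyloxy)phenyl]prop-2-enal | O=C/C=C/c1ccc(O[Si](C)(C)C(C)(C)C)cc1
F5 | step 14 | (2E)-1-{2,4-bis(tert-butyldimethylsilyloxy)-3-[(2R,4R,6S)-2-[4-(tert-butyldimethylsilyloxy)phenyl]-6-{2-[4-(tert-butyldimethylsilyloxy)phenyl]ethyl}oxan-4-yl]-6-methoxyphenyl}-3-[4-(tert-butyldimethylsilyloxy)phenyl]prop-2-en-1-ol (both carbinol epimers) | COc1cc(O[Si](C)(C)C(C)(C)C)c([C@@H]2C[C@H](CCc3ccc(O[Si](C)(C)C(C)(C)C)cc3)O[C@@H](c3ccc(O[Si](C)(C)C(C)(C)C)cc3)C2)c(O[Si](C)(C)C(C)(C)C)c1C(O)/C=C/c1ccc(O[Si](C)(C)C(C)(C)C)cc1
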